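## Retrosynthetic overview

- Glabrol (**1**) comes from MOM removal of the protected flavanone **2**.
- **2** arises from one Cu/bisoxazoline radical annulation. The aroyl radical from salicylaldehyde **3** adds to the terminal CH2 of styrene **4**. The resulting benzylic radical is captured by a chiral Cu(II)–phenoxide. This forms the C3–C4 and C2–O bonds together and sets C2 as (S).
- The pyranone ring is the only ring formed in the route, and it is formed last; both arenes are pre-built.
- **3** comes from resorcinol (**5**) by formylation to 2,4-dihydroxybenzaldehyde (**6**) and C3-prenylation with prenyl bromide (**7**).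
- **4** comes from 4-chlorophenol (**8**) by MOM protection (**9**), ortho-lithiation/prenylation (**10**) and Suzuki vinylation with potassium vinyltrifluoroborate (**11**).

Assumption: the enantiomer of the BOX ligand that delivers the (S)-C2 centre has to be confirmed empirically; I take (S,S)-Ph-BOX.

## Route

**Step 1**
Reactants: **5** resorcinol
Product: **6** 2,4-dihydroxybenzaldehyde
Conditions: POCl3, DMF, MeCN, 0 °C → rt; then H2O
Reagents that add atoms: DMF, CN(C)C=O (supplies the CHO carbon and oxygen)
Why: Vilsmeier–Haack formylation occurs para to one OH and ortho to the other, the most activated position of resorcinol.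

**Step 2**
Reactants: **6** 2,4-dihydroxybenzaldehyde; **7** prenyl bromide
Product: **3** 2,4-dihydroxy-3-(3-methylbut-2-enyl)benzaldehyde
Conditions: **7** (1.1 equiv), aq. KOH (2.2 equiv), MeOH, 0 °C → rt, 20 h; chromatographic separation from the C5 and O-alkyl isomers
Reagents that add atoms: none
Why: Phenoxide C-alkylation (SN2) at C3, the carbon flanked by both oxygens, is favoured by K⁺/water chelation, as in the known 3-prenylation of 2,4-dihydroxyacetophenone; the yield is moderate.

**Step 3**
Reactants: **8** 4-chlorophenol
Product: **9** 1-chloro-4-(methoxymethoxy)benzene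
Conditions: NaH, THF, 0 °C; then MOMCl, 0 °C → rt
Reagents that add atoms: MOMCl, COCCl
Why: Williamson-type O-alkylation gives a MOM ether that is both a protecting group and a strong ortho-directing group for the next step.

**Step 4**
Reactants: **9**; **7** prenyl bromide
Product: **10** 4-chloro-1-(methoxymethoxy)-2-(3-methylbut-2-enyl)benzene
Conditions: n-BuLi, TMEDA, Et2O, 0 °C, 3 h; then CuI (10 mol %), **7**, −30 °C → rt
Reagents that add atoms: none
Why: Directed ortho-metalation occurs next to OMOM, and the aryl chloride survives. Cu(I)-catalysed SN2 allylation of the aryllithium gives the linear prenyl group.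

**Step 5**
Reactants: **10**; **11** potassium vinyltrifluoroborate
Product: **4** 1-(methoxymethoxy)-2-(3-methylbut-2-enyl)-4-vinylbenzene
Conditions: Pd(OAc)2 (3 mol %), RuPhos (6 mol %), Cs2CO3, THF/H2O 10:1, 80 °C, 16 h; BHT added, product stored cold
Reagents that add atoms: none
Why: Suzuki–Miyaura vinylation of the aryl chloride leaves the MOM ether and prenyl alkene untouched.

**Step 6**
Reactants: **3** aldehyde (1.5 equiv); **4** styrene (limiting)
Product: **2** (S)-7-hydroxy-8,3'-diprenyl-4'-(methoxymethoxy)flavanone
Conditions: Cu(MeCN)4PF6 (10 mol %), (S,S)-Ph-BOX (12 mol %), tBuOOBz (2 equiv), 2,6-lutidine (1 equiv), MeCN, 0 °C → rt, 48 h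
Reagents that add atoms: none (tBuOOBz is only the oxidant; the product is aldehyde + styrene − 2H)
Why: Proposed new method: Cu(I)/BOX reduces the perester to tBuO• and Cu(II)–OBz. tBuO• abstracts the aldehydic H of **3**, and the nucleophilic aroyl radical adds to the terminal CH2 of the electron-rich styrene **4**. The resulting p-alkoxybenzylic radical is intercepted by the chiral Cu(II)–phenoxide formed from the 2-OH, and C–O reductive elimination from Cu(III) closes the six-membered ring and sets C2 as (S). The closest known chemistry is the enantioselective Kharasch–Sosnovsky Cu/BOX radical C–O coupling, Cu-catalysed radical carbo-oxygenation of styrenes, and radical annulation of salicylaldehydes with alkenes to chroman-4-ones.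

**Step 7**
Reactants: **2**
Product: **1** glabrol
Conditions: ZnBr2 (5 equiv), n-PrSH (10 equiv), CH2Cl2, rt, 15 min
Reagents that add atoms: none (MOM is lost as a byproduct)
Why: Mild Lewis-acid MOM cleavage with a thiol cation scavenger, as in Hoye's conditions, spares the prenyl alkenes; the conditions are non-basic, so the flavanone cannot ring-open and racemize at C2.

## Compound list

| No. | Name | SMILES | Role |
|---|---|---|---|
| 1 | Glabrol, (S)-7,4'-dihydroxy-8,3'-diprenylflavanone | CC(C)=CCc1cc([C@@H]2CC(=O)c3ccc(O)c(CC=C(C)C)c3O2)ccc1O | target |
| 2 | (S)-7-hydroxy-8,3'-diprenyl-4'-MOM-oxyflavanone | CC(C)=CCc1cc([C@@H]2CC(=O)c3ccc(O)c(CC=C(C)C)c3O2)ccc1OCOC | intermediate |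
| 3 | 2,4-dihydroxy-3-prenylbenzaldehyde | O=Cc1ccc(O)c(CC=C(C)C)c1O | intermediate |
| 4 | 1-(MOM-oxy)-2-prenyl-4-vinylbenzene | C=Cc1ccc(OCOC)c(CC=C(C)C)c1 | intermediate |
| 5 | Resorcinol | Oc1cccc(O)c1 | starting material |
| 6 | 2,4-Dihydroxybenzaldehyde | O=Cc1ccc(O)cc1O | intermediate |
| 7 | Prenyl bromide | CC(C)=CCBr | starting material |
| 8 | 4-Chlorophenol | Oc1ccc(Cl)cc1 | starting material |
| 9 | 1-Chloro-4-(methoxymethoxy)benzene | COCOc1ccc(Cl)cc1 | intermediate |
| 10 | 4-Chloro-1-(MOM-oxy)-2-prenylbenzene | COCOc1ccc(Cl)cc1CC=C(C)C | intermediate |
| 11 | Potassium vinyltrifluoroborate | C=C[B-](F)(F)F.[K+] | starting material |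

**Total steps:** 7
**Longest linear sequence:** 5 (8 → 9 → 10 → 4 → 2 → 1)

## Three steps most likely to fail

1. **Step 6 (radical annulation).** Risks are H-abstraction at the prenyl CH2 groups, a racemic cationic or quinone-methide background pathway, and low ee.
   Fallback: run the annulation without the chiral catalyst (racemic, photochemical HAT) and resolve **2** by preparative chiral SFC/HPLC.
2. **Step 2 (C3-selective prenylation).** Mixtures of C3, C5 and O-alkylation products are likely.
   Fallback: use bis-MOM-resorcinol, C2 lithiation/prenylation, and MOM removal to give 2-prenylresorcinol. Then ortho-formylate with MgCl2/Et3N/(CH2O)n, which is regiochemically unambiguous because the substrate is symmetric.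
3. **Step 4 (ortho-lithiation/prenylation).** Risks are competing lithiation next to Cl and SN2′ (branched) allylation.
   Fallback: go through allyl ether formation of **8**, Claisen rearrangement to 2-allyl-4-chlorophenol, MOM protection, and cross-metathesis with 2-methyl-2-butene (Grubbs II) to install the prenyl group.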